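**Plan**

1. Cuts: the two CHO groups (Rieche) and the benzyl groups/ring C=C (H2) go last. Then both cyclopentane bonds that tie the CH2–CH2–C(Me) unit to the carane ring (C-4–CH2 and C-5–C(Me)) are cut in one formal (3+2) step. Before that come the aryl–O–alkenyl bond (Chan–Lam) and the benzylic C–isobutyl bond (asymmetric allylic alkylation).
2. Forward: cyclopropane, then 1,3-carbonyl transposition on (S)-carvone gives the carane ketone. The allene side chain is built on the arene. After ether union, the benzoxepine and cyclopentane rings close together in step 18, followed by hydrogenation and bis-formylation.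
3. Enabling feature: carane C-4/C-5 sit at the oxidation level of an aryl enol ether (ArO–C4=C5). C-5 is nucleophilic and the ether oxygen stabilises the cation at C-4, so charge never sits next to the cyclopropane. The two carbons to be attached are 1,3-related in the cyclopentane, which corresponds to an allyl cation generated from an allene held over the π bond by the O–aryl–CH tether.
4. Stereochemistry: carane C-1/C-6 come from carvone C-5. The C-3 methyl is set cis to the cyclopropane by protonation/equilibration. The benzylic centre comes from catalyst-controlled SN2' alkylation. The three centres of step 18 follow from attack anti to the gem-dimethylcyclopropane and from the tether.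

Key step: step 18

Remark: carane numbering is used for the bicyclo[4.1.0]heptane part (C-3 bears the methyl, C-4 the oxygen, C-5 is the CH next to it, C-7 is CMe2). This part belongs to the series enantiomeric to (+)-3-carene, so it is made from (S)-carvone.

**Route**

Step 1
Reactants: 1 (S)-(+)-carvone
Product: 2 (5S)-5-(2-chloropropan-2-yl)-2-methylcyclohex-2-en-1-one
Conditions: HCl (g), Et2O, 0 °C
Reagents that add atoms: hydrogen chloride, Cl
Why: Markovnikov hydrochlorination of the electron-rich isopropenyl group should leave the conjugated enone and the stereocentre untouched.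

Step 2
Reactants: 2
Product: 3 (1R,6S)-3,7,7-trimethylbicyclo[4.1.0]hept-3-en-2-one
Conditions: KOt-Bu, THF, 0 °C, short contact time
Reagents that add atoms: none
Why: Intramolecular enolate alkylation (3-exo-tet displacement of the tertiary chloride by the α'-enolate) should give the cis-fused gem-dimethylcyclopropane, the new ring-fusion centre following from the existing one because only cis fusion is possible.

Step 3
Reactants: 3
Product: 4 3,4-epoxycaran-2-one, epoxide oxygen trans to the CMe2 bridge
Conditions: 30% H2O2, NaOH (cat.), MeOH, 0 °C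
Reagents that add atoms: hydrogen peroxide, OO
Why: Weitz–Scheffer nucleophilic epoxidation of the enone should occur on the face anti to the endo methyl of the cyclopropane.

Step 4
Reactants: 4
Product: 6 (1R,4S,6S)-3,7,7-trimethylbicyclo[4.1.0]hept-2-en-4-ol, via epoxy hydrazone 5 (not isolated)
Conditions: N2H4·H2O, AcOH (cat.), MeOH, 0 °C → rt
Reagents that add atoms: none
Why: Wharton transposition should move the oxygen to the carbon that becomes the ether carbon of the target, with loss of N2; the carbinol configuration is erased in step 5.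

Step 5
Reactants: 6
Product: 7 (1R,6S)-3,7,7-trimethylbicyclo[4.1.0]hept-2-en-4-one
Conditions: MnO2, CH2Cl2, rt
Reagents that add atoms: none
Why: MnO2 oxidation is selective for the allylic alcohol and should give the β-cyclopropyl enone.

Step 6
Reactants: 7
Product: 9 (1R,3S,6S)-3,7,7-trimethylbicyclo[4.1.0]heptan-4-one (3-methyl cis to the cyclopropane), via lithium enolate 8 (not isolated)
Conditions: LiBH(s-Bu)3, THF, −78 °C; aq. NH4Cl; then NaOMe (cat.), MeOH, rt
Reagents that add atoms: none
Why: Conjugate hydride reduction (as for carvone-type 2-methylcyclohexenones) gives the enolate; protonation from the open face and base equilibration should both place the 3-methyl cis to the cyclopropane, expected to be the more stable epimer.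

Step 7
Reactants: 9
Product: 11 (1R,3S,6R)-3,7,7-trimethylbicyclo[4.1.0]hept-4-en-4-yl trifluoromethanesulfonate, via kinetic lithium enolate 10 (not isolated)
Conditions: LiN(i-Pr)2, THF, −78 °C; then PhNTf2, −78 → 0 °C
Reagents that add atoms: N-phenylbis(trifluoromethanesulfonimide), O=S(=O)(N(c1ccccc1)S(=O)(=O)C(F)(F)F)C(F)(F)F
Why: Kinetic deprotonation at the less hindered CH2 (C-5) followed by O-triflation should fix the enol regiochemistry without touching the C-3 stereocentre.

Step 8
Reactants: 11
Product: 12 pinacol (1R,3S,6S)-3,7,7-trimethylbicyclo[4.1.0]hept-4-en-4-ylboronate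
Conditions: B2pin2, PdCl2(PPh3)2 (3 mol%), PPh3, KOPh, toluene, 50 °C
Reagents that add atoms: bis(pinacolato)diboron, CC1(C)OB(OC1(C)C)B1OC(C)(C)C(C)(C)O1
Why: Miyaura borylation of an alkenyl triflate should proceed with retention of the double-bond position.

Step 9
Reactants: 13 2,4-bis(benzyloxy)-6-hydroxybenzaldehyde
Product: 14 2,4-bis(benzyloxy)-6-{[2-(trimethylsilyl)ethoxy]methoxy}benzaldehyde
Conditions: SEMCl, i-Pr2NEt, CH2Cl2, 0 °C → rt
Reagents that add atoms: 2-(trimethylsilyl)ethoxymethyl chloride, ClCOCC[Si](C)(C)C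
Why: Phenol O-alkylation; the SEM ether should survive the Grignard, carbene and MeLi steps and is orthogonal to the benzyl ethers.

Step 10
Reactants: 14
Product: 15 ethyl (E)-3-[2,4-bis(benzyloxy)-6-(SEM-oxy)phenyl]-2-methylprop-2-enoate
Conditions: Ph3P=C(Me)CO2Et, toluene, 100 °C
Reagents that add atoms: ethyl 2-(triphenylphosphoranylidene)propanoate, CCOC(=O)C(C)=P(c1ccccc1)(c1ccccc1)c1ccccc1
Why: Wittig olefination with a stabilised ylide should give the (E)-trisubstituted enoate.

Step 11
Reactants: 15
Product: 16 (E)-3-[2,4-bis(benzyloxy)-6-(SEM-oxy)phenyl]-2-methylprop-2-en-1-ol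
Conditions: i-Bu2AlH, CH2Cl2, −78 °C
Reagents that add atoms: none
Why: 1,2-Reduction of the conjugated ester should give the allylic alcohol without touching the alkene geometry.

Step 12
Reactants: 16
Product: 18 (E)-allylic chloride of 16, via allylic mesylate 17 (not isolated)
Conditions: MsCl, Et3N, THF, −40 °C; then LiCl, DMF, 0 °C
Reagents that add atoms: lithium chloride, [Li+].[Cl-]
Why: Mesylation and chloride displacement should give the primary (E)-chloride, which is also the conjugated, thermodynamic allylic isomer.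

Step 13
Reactants: 18
Product: 19 1,5-bis(benzyloxy)-2-[(3R)-2,5-dimethylhex-1-en-3-yl]-3-(SEM-oxy)benzene
Conditions: i-BuMgBr (slow addition), Cu(thiophene-2-carboxylate) (3 mol%), BINOL-derived N,N-bis[1-(2-methoxyphenyl)ethyl]phosphoramidite (3.3 mol%, enantiomer chosen for the (R)-product), CH2Cl2, −78 °C
Reagents that add atoms: isobutylmagnesium bromide, CC(C)C[Mg]Br
Why: Copper-catalysed asymmetric allylic alkylation (anti SN2' delivery of the isobutyl group to the benzylic alkene carbon) should set the benzylic stereocentre under control of the chiral ligand.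

Step 14
Reactants: 19
Product: 20 gem-dibromocyclopropane of 19 (epimers at the new ring carbon)
Conditions: CHBr3, 50% aq. NaOH, BnEt3NCl (cat.), CH2Cl2, 0 °C → rt
Reagents that add atoms: bromoform, BrC(Br)Br
Why: Phase-transfer dibromocarbene cycloaddition to the 1,1-disubstituted alkene; the new ring stereocentre is lost in step 15.

Step 15
Reactants: 20
Product: 22 1,5-bis(benzyloxy)-2-[(4R)-3,6-dimethylhepta-1,2-dien-4-yl]-3-(SEM-oxy)benzene, via lithium carbenoid 21 (not isolated)
Conditions: MeLi, Et2O, −78 → −30 °C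
Reagents that add atoms: none
Why: Doering–LaFlamme allene synthesis: bromine–lithium exchange and ring opening of the cyclopropylidenoid should give the 1,1-disubstituted allene without touching the benzylic centre.

Step 16
Reactants: 22
Product: 23 3,5-bis(benzyloxy)-2-[(4R)-3,6-dimethylhepta-1,2-dien-4-yl]phenol
Conditions: Bu4NF, THF/DMPU, 50 °C
Reagents that add atoms: none
Why: Fluoride-induced cleavage of the aryl SEM ether should leave the benzyl ethers and the allene intact.

Step 17
Reactants: 23; 12
Product: 24 1,5-bis(benzyloxy)-2-[(4R)-3,6-dimethylhepta-1,2-dien-4-yl]-3-{[(1R,3S,6R)-3,7,7-trimethylbicyclo[4.1.0]hept-4-en-4-yl]oxy}benzene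
Conditions: Cu(OAc)2, pyridine, 4 Å molecular sieves, dry air, CH2Cl2, rt
Reagents that add atoms: none
Why: Chan–Lam oxidative C–O coupling of a phenol with an alkenylboronate at room temperature, chosen because it avoids organopalladium species that would add to the allene.

Step 18
Reactants: 24
Product: 27 bridged cyclopentene (the 2,4-di-O-benzyl, deformyl analogue of the target with CH=CH in place of CH2–CH2), via vinylgold oxocarbenium ion 25 (not isolated), via gold carbene 26 (not isolated)
Conditions: [1,3-bis(2,6-diisopropylphenyl)imidazol-2-ylidene]AuCl (5 mol%), AgSbF6 (5 mol%), CH2Cl2, −20 °C → rt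
Reagents that add atoms: none
Why: Proposed new method: the cationic complex of monovalent gold should turn the allene into a 2-aurated allyl cation whose fully substituted terminus is attacked by the nucleophilic β-carbon of the aryl enol ether (carane C-5), closing the benzoxepine ring (exo at the allyl terminus, enol ether π bond endocyclic) and leaving an aryl-oxocarbenium ion at C-4 plus a vinylgold unit (25); the CH2 terminus of the vinylgold then adds 5-exo to the oxocarbenium carbon to close the cyclopentane as gold carbene 26, and a 1,2-hydride shift releases cyclopentene 27 and the catalyst. The closest known reactions are the platinum- and gold-catalysed formal (3+2) cycloadditions of allenes with enol ethers or indoles through 2-metalla-allyl cations and metal carbenes, and the gold-catalysed (4+3) cycloaddition of allene-dienes; none has been shown in this bridging mode between an unactivated 1,1-dialkylallene and an aryl enol ether. Both new bonds must form on the face of the cyclohexene anti to the gem-dimethylcyclopropane and the cis C-3 methyl, which sets C-4 and C-5; the quaternary allyl terminus is set by the tether, because the O–aryl–CH bridge can join the oxygen on C-4 and that carbon only on one face of the new five-membered ring, and the benzylic centre is already in place. Regioselectivity (tertiary terminus to C-5, CH2 terminus to C-4) should follow from the polarity of the enol ether and from a seven- rather than nine-membered first closure. The step needs (3+2) over (2+2) closure, which the strongly donating carbene ligand (favouring the gold-carbene pathway) and the strain of the alternative bridged cyclobutane should secure.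

Step 19
Reactants: 27
Product: 28 deformyl target (diphenol with the saturated cyclopentane)
Conditions: H2 (1 atm), Pd/C, EtOAc/MeOH, rt
Reagents that add atoms: none
Why: Heterogeneous hydrogenation of the strained cis-disubstituted cyclopentene and hydrogenolysis of both benzyl ethers in one operation; no stereocentre is created and the unconjugated cyclopropane should survive at 1 atm.

Step 20
Reactants: 28
Product: 30 CNP0202714.1, via bis(α-chloro ether) 29 (not isolated)
Conditions: Cl2CHOMe, TiCl4, CH2Cl2, −78 → 0 °C; then H2O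
Reagents that add atoms: dichloromethyl methyl ether, COC(Cl)Cl; water, O
Why: Rieche formylation: titanium-phenoxide-directed C-formylation at the only two free ring positions, with hydrolysis of 29 on work-up, should give the dialdehyde.

**Compound list**

1 | (S)-(+)-carvone | CC(=C)[C@H]1CC=C(C)C(=O)C1 | starting material
2 | (5S)-5-(2-chloropropan-2-yl)-2-methylcyclohex-2-en-1-one | CC(C)(Cl)[C@H]1CC=C(C)C(=O)C1 | intermediate
3 | (1R,6S)-3,7,7-trimethylbicyclo[4.1.0]hept-3-en-2-one | CC1=CC[C@H]2[C@@H](C1=O)C2(C)C | intermediate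
4 | 3,4-epoxycaran-2-one (epoxide trans to CMe2) | C[C@]12O[C@H]1C[C@H]3[C@@H](C2=O)C3(C)C | intermediate
5 | hydrazone of 4 | C[C@]12O[C@H]1C[C@H]3[C@@H](C2=NN)C3(C)C | intermediate (not isolated)
6 | (1R,4S,6S)-3,7,7-trimethylbicyclo[4.1.0]hept-2-en-4-ol | CC1=C[C@@H]2[C@H](C[C@@H]1O)C2(C)C | intermediate
7 | (1R,6S)-3,7,7-trimethylbicyclo[4.1.0]hept-2-en-4-one | CC1=C[C@@H]2[C@H](CC1=O)C2(C)C | intermediate
8 | lithium C-3/C-4 enolate from conjugate reduction of 7 | CC1=C([O-])C[C@H]2[C@@H](C1)C2(C)C.[Li+] | intermediate (not isolated)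
9 | (1R,3S,6S)-3,7,7-trimethylbicyclo[4.1.0]heptan-4-one | C[C@H]1C[C@@H]2[C@H](CC1=O)C2(C)C | intermediate
10 | kinetic lithium C-4/C-5 enolate of 9 | C[C@H]1C[C@@H]2[C@H](C=C1[O-])C2(C)C.[Li+] | intermediate (not isolated)
11 | (1R,3S,6R)-3,7,7-trimethylbicyclo[4.1.0]hept-4-en-4-yl triflate | C[C@H]1C[C@@H]2[C@H](C=C1OS(=O)(=O)C(F)(F)F)C2(C)C | intermediate
12 | pinacol (1R,3S,6S)-3,7,7-trimethylbicyclo[4.1.0]hept-4-en-4-ylboronate | C[C@H]1C[C@@H]2[C@H](C=C1B3OC(C)(C)C(C)(C)O3)C2(C)C | intermediate
13 | 2,4-bis(benzyloxy)-6-hydroxybenzaldehyde | O=Cc1c(O)cc(OCc2ccccc2)cc1OCc1ccccc1 | starting material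
14 | 2,4-bis(benzyloxy)-6-(SEM-oxy)benzaldehyde | O=Cc1c(OCOCC[Si](C)(C)C)cc(OCc2ccccc2)cc1OCc1ccccc1 | intermediate
15 | ethyl (E)-3-aryl-2-methylprop-2-enoate | CCOC(=O)/C(C)=C/c1c(OCOCC[Si](C)(C)C)cc(OCc2ccccc2)cc1OCc1ccccc1 | intermediate
16 | (E)-3-aryl-2-methylprop-2-en-1-ol | OC/C(C)=C/c1c(OCOCC[Si](C)(C)C)cc(OCc2ccccc2)cc1OCc1ccccc1 | intermediate
17 | allylic mesylate of 16 | CS(=O)(=O)OC/C(C)=C/c1c(OCOCC[Si](C)(C)C)cc(OCc2ccccc2)cc1OCc1ccccc1 | intermediate (not isolated)
18 | (E)-allylic chloride | ClC/C(C)=C/c1c(OCOCC[Si](C)(C)C)cc(OCc2ccccc2)cc1OCc1ccccc1 | intermediate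
19 | 1,5-bis(benzyloxy)-2-[(3R)-2,5-dimethylhex-1-en-3-yl]-3-(SEM-oxy)benzene | CC(C)C[C@H](C(C)=C)c1c(OCOCC[Si](C)(C)C)cc(OCc2ccccc2)cc1OCc1ccccc1 | intermediate
20 | gem-dibromocyclopropane of 19 (epimers at the ring carbon) | CC(C)C[C@H](C1(C)CC1(Br)Br)c1c(OCOCC[Si](C)(C)C)cc(OCc2ccccc2)cc1OCc1ccccc1 | intermediate
21 | 1-bromo-1-lithiocyclopropane carbenoid from 20 | CC(C)C[C@H](C1(C)CC1([Li])Br)c1c(OCOCC[Si](C)(C)C)cc(OCc2ccccc2)cc1OCc1ccccc1 | intermediate (not isolated)
22 | 1,5-bis(benzyloxy)-2-[(4R)-3,6-dimethylhepta-1,2-dien-4-yl]-3-(SEM-oxy)benzene | CC(C)C[C@H](C(C)=C=C)c1c(OCOCC[Si](C)(C)C)cc(OCc2ccccc2)cc1OCc1ccccc1 | intermediate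
23 | 3,5-bis(benzyloxy)-2-[(4R)-3,6-dimethylhepta-1,2-dien-4-yl]phenol | CC(C)C[C@H](C(C)=C=C)c1c(O)cc(OCc2ccccc2)cc1OCc1ccccc1 | intermediate
24 | aryl enol ether of 23 with the carane C-4/C-5 alkene | CC(C)C[C@H](C(C)=C=C)c1c(OC2=C[C@H]3[C@@H](C[C@@H]2C)C3(C)C)cc(OCc2ccccc2)cc1OCc1ccccc1 | intermediate
25 | vinylgold aryl-oxocarbenium cation (benzoxepine closed) | CC(C)C[C@H]1c2c(OCc4ccccc4)cc(OCc4ccccc4)cc2[O+]=C2[C@@H]([C@]1(C)C(=C)[Au-]C5=[N+](c6c(C(C)C)cccc6C(C)C)C=CN5c6c(C(C)C)cccc6C(C)C)[C@H]1[C@@H](C[C@@H]2C)C1(C)C | intermediate (not isolated)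
26 | cyclopentylidene gold carbene cation | CC(C)C[C@H]1c2c(OCc4ccccc4)cc(OCc4ccccc4)cc2O[C@]23CC(=[Au]C5=[N+](c6c(C(C)C)cccc6C(C)C)C=CN5c6c(C(C)C)cccc6C(C)C)[C@@]1(C)[C@H]2[C@H]1[C@@H](C[C@@H]3C)C1(C)C | intermediate (not isolated)
27 | bridged cyclopentene, di-O-benzyl, deformyl | CC(C)C[C@H]1c2c(OCc4ccccc4)cc(OCc4ccccc4)cc2O[C@]23C=C[C@@]1(C)[C@H]2[C@H]1[C@@H](C[C@@H]3C)C1(C)C | intermediate
28 | deformyl target (diphenol) | CC(C)C[C@H]1c2c(O)cc(O)cc2O[C@]23CC[C@@]1(C)[C@H]2[C@H]1[C@@H](C[C@@H]3C)C1(C)C | intermediate
29 | bis[chloro(methoxy)methyl] adduct of 28 | CC(C)C[C@H]1c2c(O)c(C(Cl)OC)c(O)c(C(Cl)OC)c2O[C@]23CC[C@@]1(C)[C@H]2[C@H]1[C@@H](C[C@@H]3C)C1(C)C | intermediate (not isolated)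
30 | CNP0202714.1 | CC(C)C[C@H]1c2c(O)c(C=O)c(O)c(C=O)c2O[C@]23CC[C@@]1(C)[C@H]2[C@H]1[C@@H](C[C@@H]3C)C1(C)C | target

**Step count and risks**

Total steps: 20. Longest linear sequence: 12 steps (steps 1–8 or 9–16, then 17–20).

Steps most likely to fail:

Step 18. The vinylgold may close through its metal-bearing carbon to a cyclobutane. The oxocarbenium ion may lose a proton before the second ring closes. The allene may isomerise to a conjugated diene. Fallback with known reactions, starting from 24: the same gold catalyst in the presence of methanol (gold-catalysed alkoxycyclisation of an allene–ene) should close only the benzoxepine and trap the cation as the mixed methyl aryl ketal F1, which carries a vinyl group on the quaternary carbon. Sakurai allylation (allyltrimethylsilane, TMSOTf, CH2Cl2, −78 °C) of the oxocarbenium ion regenerated from F1 should add the allyl group anti to the cyclopropane and give the C-4 allyl compound F2. Isomerisation with RuHCl(CO)(PPh3)3 in toluene at 80 °C should give the (E)-propenyl compound F3. Ring-closing metathesis of F3 with the second-generation Grubbs catalyst then returns to the route at 27.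

Step 17. Transmetalation of the hindered, α-branched alkenylboronate may be slow, so that protodeboronation, homocoupling or oxidation of the electron-rich phenol wins. Fallback, starting from 12: iododeboronation (NaOH, then I2, THF/H2O) should give the alkenyl iodide F4. Ullmann-type C–O coupling of F4 with phenol 23 (CuI, N,N-dimethylglycine, Cs2CO3, dioxane, 90 °C) returns to the route at 24.

Step 13. Ionisation of the very electron-rich cinnamyl chloride (uncatalysed alkylation) and steric blocking of the benzylic carbon by two ortho substituents may erode regio- and enantioselectivity. Fallback, starting from 16: Sharpless asymmetric epoxidation (Ti(Oi-Pr)4, D-(−)-diethyl tartrate, t-BuOOH, 4 Å sieves, −20 °C) should give the (2R,3R)-epoxy alcohol F5. Opening at the benzylic carbon with inversion by an isobutyl cuprate (i-BuMgBr, CuI, THF, −40 °C) should give the 1,2-diol F6. Corey–Winter olefination (thiocarbonyldiimidazole to the cyclic thionocarbonate F7, then P(OMe)3, 110 °C) returns to the route at 19.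

**Further compounds**

F1 | step 18 | mixed methyl aryl ketal (benzoxepine closed, OMe on carane C-4 as epimers, vinyl on the quaternary carbon) | CC(C)C[C@H]1c2c(OCc4ccccc4)cc(OCc4ccccc4)cc2OC2(OC)[C@@H]([C@]1(C)C=C)[C@H]3[C@@H](C[C@@H]2C)C3(C)C
F2 | step 18 | C-4 allyl analogue of F1 (allyl anti to the cyclopropane) | CC(C)C[C@H]1c2c(OCc4ccccc4)cc(OCc4ccccc4)cc2O[C@]2(CC=C)[C@@H]([C@]1(C)C=C)[C@H]3[C@@H](C[C@@H]2C)C3(C)C
F3 | step 18 | C-4 (E)-prop-1-enyl analogue | CC(C)C[C@H]1c2c(OCc4ccccc4)cc(OCc4ccccc4)cc2O[C@]2(/C=C/C)[C@@H]([C@]1(C)C=C)[C@H]3[C@@H](C[C@@H]2C)C3(C)C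
F4 | step 17 | (1R,3S,6R)-4-iodo-3,7,7-trimethylbicyclo[4.1.0]hept-4-ene | C[C@H]1C[C@@H]2[C@H](C=C1I)C2(C)C
F5 | step 13 | [(2R,3R)-3-aryl-2-methyloxiran-2-yl]methanol (aryl as in 16) | OC[C@@]1(C)O[C@@H]1c1c(OCOCC[Si](C)(C)C)cc(OCc2ccccc2)cc1OCc1ccccc1
F6 | step 13 | 3-aryl-2,5-dimethylhexane-1,2-diol (benzylic centre as in 19) | CC(C)C[C@H]([C@](C)(O)CO)c1c(OCOCC[Si](C)(C)C)cc(OCc2ccccc2)cc1OCc1ccccc1
F7 | step 13 | cyclic thionocarbonate of F6 | CC(C)C[C@H]([C@@]1(C)COC(=S)O1)c1c(OCOCC[Si](C)(C)C)cc(OCc2ccccc2)cc1OCc1ccccc1
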